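Everything rests on cutting the exocyclic C7–C1 bond at the diene oxidation level. C1 is the only carbon-branched atom of the cyclohexene ring and sits next to the cis C5/C6 diol, exactly the pattern of the microbial cis-dihydrodiol of bromobenzene, whose C–Br carbon becomes C1. A Stille hydroxymethylation of the bromodiene acetonide joins C7 to C1 and unveils a primary allylic alcohol, which then steers an anti epoxidation of C1=C2 and a titanium-guided benzoate opening at allylic C2, setting the trans C1–OH/C2–OBz pair. Acetonide hydrolysis and site-selective benzoylation of O7 and allylic O5 complete the target. Numbering: C1 quaternary carbinol carbon, C2/C5 benzoyloxy carbons, C3=C4 alkene, C6 secondary carbinol, C7 exocyclic CH2.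

Key step: step 2

Remark: diol 1 (the fermentation-derived cis-dihydrodiol of bromobenzene) is taken as a commercial, enantiopure starting material; "upper face" means the ring face opposite the C5/C6 oxygens.

Step 1
Reactants: 1 (1S,2S)-3-bromocyclohexa-3,5-diene-1,2-diol
Product: 2 (3aS,7aS)-4-bromo-2,2-dimethyl-3a,7a-dihydro-1,3-benzodioxole
Conditions: 2,2-dimethoxypropane, TsOH·H2O (cat.), acetone, 0 °C to rt
Reagents that add atoms: 2,2-dimethoxypropane COC(C)(C)OC
Why: Acid-catalysed transacetalisation (acetonide formation) closes a cis-fused dioxolane on the cis-diol without touching either stereocentre, and the new ring later shields the lower face of the diene.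

Step 2
Reactants: 2 (3aS,7aS)-4-bromo-2,2-dimethyl-3a,7a-dihydro-1,3-benzodioxole; 3 (tributylstannyl)methanol
Product: 4 [(3aR,7aS)-2,2-dimethyl-3a,7a-dihydro-1,3-benzodioxol-4-yl]methanol
Conditions: Pd(PPh3)4 (5 mol %), CuI (10 mol %), CsF (2 equiv), DMF, 45 °C
Reagents that add atoms: none
Why: Oxidative addition of zerovalent palladium into the C1–Br bond of 2 gives an alkenylpalladium bromide; fluoride- and copper-assisted transmetalation then transfers the hydroxymethyl group of 3, and reductive elimination forms the C7–C1 bond. The closest known reaction type is the Stille hydroxymethylation of aryl and alkenyl halides with (tributylstannyl)methanol. No ring is closed and no stereocentre is created; C5 and C6 are untouched, and the new primary allylic alcohol is the control element for the two steps that set C1 and C2. The step needs selective transfer of CH2OH over butyl, which the α-oxygen and the CuI/CsF activation should secure, and it must outrun Diels–Alder dimerisation and aromatisation of the diene, which the low temperature and neutral medium should secure.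

Step 3
Reactants: 4 [(3aR,7aS)-2,2-dimethyl-3a,7a-dihydro-1,3-benzodioxol-4-yl]methanol
Product: 5 [(1S,2S,5S,6S)-1,2-epoxy-5,6-(isopropylidenedioxy)cyclohex-3-en-1-yl]methanol (oxirane oxygen on the upper face)
Conditions: VO(acac)2 (3 mol %), t-BuOOH (1.3 equiv, decane), CH2Cl2, 0 °C
Reagents that add atoms: tert-butyl hydroperoxide CC(C)(C)OO
Why: Hydroxyl-directed vanadium-catalysed epoxidation of an allylic alcohol: the vanadate ester of O7 delivers oxygen only to the proximal C1=C2 bond, and the cis-fused acetonide blocks the lower face, so the oxirane should form anti to O5/O6 and thereby set C1 and C2.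

Step 4
Reactants: 5 [(1S,2S,5S,6S)-1,2-epoxy-5,6-(isopropylidenedioxy)cyclohex-3-en-1-yl]methanol
Product: 6 (3aS,4S,5R,7aS)-4-hydroxy-4-(hydroxymethyl)-2,2-dimethyl-3a,4,5,7a-tetrahydro-1,3-benzodioxol-5-yl benzoate
Conditions: Ti(OiPr)4 (1.5 equiv), PhCO2H (1.5 equiv), CH2Cl2, 0 °C to rt; aq. tartaric acid work-up
Reagents that add atoms: benzoic acid OC(=O)c1ccccc1
Why: Titanium-mediated C3-selective opening of a 2,3-epoxy alcohol: chelation of O7 and the oxirane oxygen to titanium directs benzoate to the distal, allylic C2 by backside attack, which inverts C2 (benzoate on the lower face) and leaves the C1–O bond intact as the upper-face tertiary alcohol.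

Step 5
Reactants: 6 (3aS,4S,5R,7aS)-4-hydroxy-4-(hydroxymethyl)-2,2-dimethyl-3a,4,5,7a-tetrahydro-1,3-benzodioxol-5-yl benzoate
Product: 7 (1R,2R,5S,6S)-1,5,6-trihydroxy-1-(hydroxymethyl)cyclohex-3-en-2-yl benzoate
Conditions: AcOH/H2O 4:1, 45 °C
Reagents that add atoms: none
Why: Acid-catalysed acetal hydrolysis frees the cis C5/C6 diol under conditions too mild to ionise the allylic benzoate or to move acyl groups, with no stereocentre involved.

Step 6
Reactants: 7 (1R,2R,5S,6S)-1,5,6-trihydroxy-1-(hydroxymethyl)cyclohex-3-en-2-yl benzoate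
Product: 9 [(1R,2R,5S,6S)-2,5-bis(benzoyloxy)-1,6-dihydroxycyclohex-3-en-1-yl]methyl benzoate, via 7-O-benzoate 8 (not isolated)
Conditions: BzCl (2.1 equiv), pyridine, CH2Cl2, −40 to −10 °C
Reagents that add atoms: benzoyl chloride O=C(Cl)c1ccccc1
Why: Kinetically controlled site-selective acylation: the primary O7–H should react first and the allylic O5–H next, whereas O6–H (flanked by the quaternary C1 and by C5) and the tertiary O1–H are too hindered to react at low temperature, and no stereocentre is touched.

Compound list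
1 | (1S,2S)-3-bromocyclohexa-3,5-diene-1,2-diol | O[C@H]1C=CC=C(Br)[C@H]1O | starting material
2 | (3aS,7aS)-4-bromo-2,2-dimethyl-3a,7a-dihydro-1,3-benzodioxole | CC1(C)O[C@H]2C=CC=C(Br)[C@H]2O1 | intermediate
3 | (tributylstannyl)methanol | CCCC[Sn](CCCC)(CCCC)CO | starting material
4 | [(3aR,7aS)-2,2-dimethyl-3a,7a-dihydro-1,3-benzodioxol-4-yl]methanol | CC1(C)O[C@H]2C=CC=C(CO)[C@H]2O1 | intermediate
5 | [(1S,2S,5S,6S)-1,2-epoxy-5,6-(isopropylidenedioxy)cyclohex-3-en-1-yl]methanol, oxirane anti to the acetonide | CC1(C)O[C@H]2C=C[C@@H]3O[C@]3(CO)[C@H]2O1 | intermediate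
6 | (3aS,4S,5R,7aS)-4-hydroxy-4-(hydroxymethyl)-2,2-dimethyl-3a,4,5,7a-tetrahydro-1,3-benzodioxol-5-yl benzoate | CC1(C)O[C@H]2C=C[C@@H](OC(=O)c3ccccc3)[C@@](O)(CO)[C@H]2O1 | intermediate
7 | (1R,2R,5S,6S)-1,5,6-trihydroxy-1-(hydroxymethyl)cyclohex-3-en-2-yl benzoate | O[C@H]1C=C[C@@H](OC(=O)c2ccccc2)[C@@](O)(CO)[C@H]1O | intermediate
8 | [(1R,2R,5S,6S)-2-(benzoyloxy)-1,5,6-trihydroxycyclohex-3-en-1-yl]methyl benzoate | O[C@H]1C=C[C@@H](OC(=O)c2ccccc2)[C@@](O)(COC(=O)c2ccccc2)[C@H]1O | intermediate
9 | [(1R,2R,5S,6S)-2,5-bis(benzoyloxy)-1,6-dihydroxycyclohex-3-en-1-yl]methyl benzoate | O=C(OC[C@]1(O)[C@H](OC(=O)c2ccccc2)C=C[C@H](OC(=O)c2ccccc2)[C@@H]1O)c1ccccc1 | target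

Total step count: 6. Longest linear sequence: 6 steps.

Steps most likely to fail

Step 6. The discrimination between O5–H and O6–H may erode, or acylation may run on to a tetrabenzoate. The fallback sets out from 7 and returns at 9. tBu2Si(OTf)2 with 2,6-lutidine in DMF at 0 °C should bridge the primary O7 and the cis-disposed O6 in a six-membered ring, giving the 6,7-O-(di-tert-butylsilylene) derivative F4. BzCl, pyridine and catalytic DMAP then acylate the only reactive hydroxyl left, O5–H, to give the 5-O-benzoyl silylene F5. HF·pyridine in THF removes the silylene without acyl migration and gives the 2,5-dibenzoate triol F6. One equivalent of BzCl in pyridine at −40 °C then acylates the primary O7–H to give 9.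

Step 2. Transfer of the sp3 hydroxymethyl group from tin may be slow, so that thermal dimerisation or aromatisation of the diene overtakes the coupling. The fallback reverses the polarity, sets out from 2 and returns at 4. Bromine–lithium exchange with t-BuLi (2 equiv) in Et2O at −78 °C gives [(3aR,7aS)-2,2-dimethyl-3a,7a-dihydro-1,3-benzodioxol-4-yl]lithium F1. This is trapped at −78 °C with monomeric formaldehyde (cracked paraformaldehyde) to give 4 after NH4Cl work-up.

Step 4. Lewis-acid activation may ionise the vinyl oxirane, leading to conjugate opening at C4 or loss of the anti stereochemistry, and the new ester may migrate. The fallback separates C–O bond formation from acylation, sets out from 5 and returns at 8. Hydrolysis in hot water with catalytic sodium benzoate (no Lewis acid, direct backside attack at allylic C2) should give the triol acetonide F2. BzCl (2.2 equiv), pyridine and catalytic DMAP at 0 °C acylate O7 and O2 and leave the tertiary O1–H, giving the dibenzoate acetonide F3. AcOH/H2O as in step 5 then gives 8, now isolated, and one equivalent of BzCl under the conditions of step 6 converts it into 9.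

Further compounds
F1 | step 2 | [(3aR,7aS)-2,2-dimethyl-3a,7a-dihydro-1,3-benzodioxol-4-yl]lithium | CC1(C)O[C@H]2C=CC=C([Li])[C@H]2O1
F2 | step 4 | (3aS,4S,5R,7aS)-4-(hydroxymethyl)-2,2-dimethyl-3a,4,5,7a-tetrahydro-1,3-benzodioxole-4,5-diol | CC1(C)O[C@H]2C=C[C@@H](O)[C@@](O)(CO)[C@H]2O1
F3 | step 4 | [(3aS,4S,5R,7aS)-5-(benzoyloxy)-4-hydroxy-2,2-dimethyl-3a,4,5,7a-tetrahydro-1,3-benzodioxol-4-yl]methyl benzoate | CC1(C)O[C@H]2C=C[C@@H](OC(=O)c3ccccc3)[C@@](O)(COC(=O)c3ccccc3)[C@H]2O1
F4 | step 6 | 6,7-O-(di-tert-butylsilylene) derivative of 7 (six-membered silylene across O6 and O7; O1–H and O5–H free) | O[C@H]1C=C[C@@H](OC(=O)c3ccccc3)[C@@]2(O)CO[Si](C(C)(C)C)(C(C)(C)C)O[C@@H]12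
F5 | step 6 | 5-O-benzoyl-6,7-O-(di-tert-butylsilylene) derivative of 7 | O=C(O[C@H]1C=C[C@@H](OC(=O)c3ccccc3)[C@@]2(O)CO[Si](C(C)(C)C)(C(C)(C)C)O[C@@H]12)c1ccccc1
F6 | step 6 | (1R,2R,5S,6S)-1,6-dihydroxy-1-(hydroxymethyl)cyclohex-3-ene-2,5-diyl dibenzoate | O=C(O[C@H]1C=C[C@@H](OC(=O)c2ccccc2)[C@@](O)(CO)[C@H]1O)c1ccccc1
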